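**Remark on the chemistry:** the target has no stereocentre and is achiral, so "single enantiomer" is read as the single geometric and tautomeric form drawn (6E alkene, chelated 4Z enol at C5); aldehyde 2 is taken as a catalogue compound.

Chain numbering used throughout follows the name (4Z,6E)-5-hydroxy-1,7-bis(4-hydroxy-3-methoxyphenyl)hepta-4,6-dien-3-one: C1–C7, ring B on C1, ring A on C7.

## Analysis of the target

Compound 8 is an open-chain 1,7-diarylheptanoid, C21H22O6, with two identical 4-hydroxy-3-methoxyphenyl rings, and no ring has to be built. The only stereochemical elements are the 6E styryl alkene and the 4Z enol. The enol is held by the O–H···O=C3 hydrogen bond and is under tautomeric control, which also places it at C5, in conjugation with C6=C7 and ring A. About C4 the chain is almost symmetric: the arm C5–C6H=C7H–ring A and the arm C3–C2H2–C1H2–ring B differ by two hydrogen atoms only, so 8 is the 1,2-dihydro derivative of symmetric curcumin (A5 below). That small difference is the whole problem, because a reagent that can build, reduce or oxidise one arm meets a nearly identical second arm.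

The plan rests on the triad C3(=O)–C2H2–C1H2 next to ring B. It is the redox isomer of a secondary allylic alcohol C3H(OH)–C2H=C1H. Hence 8 is a constitutional isomer of the aldol adduct of a C11 styryl methyl ketone and a C10 cinnamaldehyde (C11H12O3 + C10H10O3 = C21H22O6).

The sensitive groups are:
- the β-keto-enol C3–C5 (retro-Claisen cleavage and autoxidation in base, chelation of metals);
- the two guaiacol-type phenols (oxidation, quinone methide formation through C1 or C7);
- the electron-rich enone (Michael addition, E/Z photoisomerisation).

## Retrosynthetic reasoning

**8 ⇒ 7.** Only the O–acetyl bond on ring B is cut. The acetate costs no step, because it comes with the commercial aldehyde 2, and it does three jobs.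
- It keeps the aldehyde of 2 electrophilic. A free phenoxide para to the enal would turn it into a vinylogous carboxylate.
- It lowers the donor strength of ring B, so the allylic C3–O bond of 5 is slow to ionise.
- It blocks quinone methide formation on that arm.

The forward reaction has to remove an aryl ester without cleaving the β-diketone.

**7 ⇒ 5 (key disconnection).** No carbon–carbon bond is cut. The hydrogen on C1 is moved back to C3 and the hydrogen on C2 back to oxygen, so C3=O becomes a carbinol and C1–C2 becomes an E alkene.
- *Why here:* the move turns the unsymmetric target into 5, in which both arms are cinnamyl-type. It makes the central cut between two monomers of one family legitimate. The "extra H2" that distinguishes 8 from its symmetric parent is stored in 5 as C3–H and O–H, which is exactly what an aldol addition delivers.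
- *What is gained:* no external reductant or oxidant is needed, one hydride equivalent is fixed per molecule, and the β-diketone appears only in the last skeletal operation under near-neutral conditions.
- *What the forward reaction must achieve:* it must carry the hydride from C3 to C1, through the metal-bound dienedione 6, faster than 5 loses water across C3–C4 or falls apart by retro-aldol cleavage.
- *Why site selectivity does not matter:* the two arms of 6 differ only in the remote acetyl group, so return of the hydride to either arm ends in 8 after deacetylation.

"Iridium-catalysed redox isomerisation of the bis-cinnamyl aldol 5" is not the sentence with which this target is usually opened.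

**5 ⇒ 1 + 2.** The central C3–C4 bond is cut, which splits the chain into a C11 and a C10 half, the most convergent cut available. Ketone 1 has a single enolisable position, its methyl group (the future C4), so no regiochemical question arises. Aldehyde 2 cannot enolise at its aldehyde end, so no self-aldol competes. The forward reaction is a directed aldol addition through 3 and 4. It must stop at the addition stage and add 1,2 to the enal.

## Alternatives that were turned down

**Alternative 1:** cut at C6=C7, the textbook route. The forward key step is a boron-templated, amine-catalysed aldol condensation of vanillin A1 with the terminal methyl group of 6-(4-hydroxy-3-methoxyphenyl)hexane-2,4-dione A4, whose central carbon is blocked by the boron chelate. A4 comes from acetylacetone A2 by the same condensation with A1, which gives (E)-6-(4-hydroxy-3-methoxyphenyl)hex-5-ene-2,4-dione A3, followed by catalytic hydrogenation. It was turned down for these reasons: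
- The two methyl groups of A2 are homotopic, so the first condensation is selective only through an excess of A2.
- The arms are told apart only by the order of events, with an external reduction wedged between two runs of the same reaction.
- The sequence is strictly linear, and its last step adds only a C8 piece.
- The β-diketone has to be chelated and released twice.
- It needs as many steps as the present plan and carries no strategic idea.

**Alternative 2:** no skeletal bond is cut; only C1–H and C2–H are formed by partial conjugate reduction or semihydrogenation of curcumin A5. It was turned down for these reasons:
- The two enone arms of A5 are interchanged by enol tautomerism and are chemically equivalent.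
- The arm that remains in 8 is still an aryl enone of almost the same electrophilicity and the same affinity for a metal surface.
- Nothing in the structure stops the reaction after one equivalent, so a near-statistical mixture of A5, 8 and tetrahydrocurcumin A6 must be expected.
- These three compounds share all polar groups, which makes separation the real task.
- The precursor is as complex as the product, so the key step simplifies nothing.

**Alternative 3:** cut both bonds at C5 (C4–C5 and C5–C6). The forward key step is a three-component, palladium-catalysed carbonylative α-alkenylation. The O-silylated (E)-β-bromostyrene A7 adds oxidatively to palladium, carbon monoxide A8 inserts, and the styrylacyl–palladium species is taken up by the enolate of O-silylated zingerone A9 to give the bis-silyl ether A10 of the target. The idea is attractive because C5 comes from a C1 gas and the diketone forms in one operation. It was turned down for these reasons: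
- A9 can enolise toward C4 or toward C2, and warm equilibrating catalysis gives the structure no means to fix the site.
- The strong base forces both phenols to be masked and unmasked.
- A7 has to be made in two steps.
- Direct α-alkenylation without insertion, O-acylation of the enolate and chelation of palladium by the diketonate all compete.
- The route would need about twice as many steps as the one chosen.

Key step: step 2

## Route

Step 1
Reactants: 1 dehydrozingerone [(E)-4-(4-hydroxy-3-methoxyphenyl)but-3-en-2-one]; 2 (E)-4-acetoxy-3-methoxycinnamaldehyde
Product: 5 (±)-(1E,6E)-1-(4-acetoxy-3-methoxyphenyl)-3-hydroxy-7-(4-hydroxy-3-methoxyphenyl)hepta-1,6-dien-5-one (ketol; chain numbered as in the target), via dilithium phenoxide-enolate 3 (not isolated), via dilithium aldolate 4 (not isolated)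
Conditions: LDA (commercial solution, 2.1 equiv), THF, −78 °C; then 2 (1.05 equiv), THF, −78 °C; AcOH (2.5 equiv), −78 °C → rt
Reagents that add atoms: none
Why: Directed aldol addition of a preformed lithium enolate: the first equivalent of LDA takes the phenol proton and the second the only enolisable position of 1 (its methyl group, the future C4), a dianion mode that is known for unprotected phenolic methyl ketones, and 2 cannot enolise at its aldehyde end. At −78 °C a lithium enolate adds 1,2 to an enal under kinetic control much faster than it attacks or deprotonates an aryl acetate, and the cold acid quench stops the sequence at the addition stage. The new C3 carbinol centre is formed racemic, which is of no consequence because step 2 erases it.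

Step 2
Reactants: 5 ketol
Product: 7 (4Z,6E)-1-(4-acetoxy-3-methoxyphenyl)-5-hydroxy-7-(4-hydroxy-3-methoxyphenyl)hepta-4,6-dien-3-one (ring-B acetate of the target), via iridium-bound O-acetylcurcumin 6 (not isolated)
Conditions: [Cp*IrCl2]2 (2.5 mol %), degassed THF–H2O (1:1), 30 °C, Ar, subdued light
Reagents that add atoms: none
Why: Redox isomerisation of a secondary allylic alcohol to the saturated ketone (formal 1,3-hydride shift), a known reaction type for aryl-substituted secondary allylic alcohols with base-free Cp*Ir(III) halide catalysts in aqueous THF near room temperature; the related isomerisation of Morita–Baylis–Hillman-type allylic alcohols shows that such catalysis can end in an enolisable 1,3-dicarbonyl compound. Mechanism: the C3 hydroxyl binds to iridium as alkoxide, β-hydride elimination of C3–H gives a Cp*Ir–H that holds the cross-conjugated dienedione 6, the hydride returns in a conjugate sense to the benzylic carbon C1, and water protonates the iridium enolate at C2 and frees 7. In this single operation the C3 carbonyl, with it the whole C3–C4–C5 keto-enol chelate, and the saturated C1–C2 bridge are created, that is, both features that set the target apart from its symmetric parent, without any external oxidant or reductant. No ring is closed and no stereocentre is formed: the racemic carbinol centre of 5 is erased, the C6=C7 alkene keeps its E geometry, and the 4Z enol at C5 results from tautomeric equilibration under the control of the O–H···O=C3 hydrogen bond and of conjugation with ring A. The selectivity needed is one hydride per molecule and no more, and the substrate secures it, since each molecule of 5 carries exactly one hydride equivalent (C3–H), so that over-reduction could only arise from hydrogen transfer between molecules. The site of hydride return is not critical, because the two enone arms of 6 differ only in the remote O-acetyl group and delivery to either arm gives, after step 3, the same compound 8. The medium is kept free of base and near 30 °C because the competing processes, retro-aldol cleavage of C3–C4 and loss of water across C3–C4, are driven by base or heat, and because without base a β-keto-enol binds the metal centre only reversibly. The acetate on ring B lowers the donor strength of that ring and blocks quinone methide formation, so that ionisation of the allylic C3–O bond is held back, while phenol, aryl acetate and enone are inert to the catalyst.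

Step 3
Reactants: 7 ring-B acetate of the target
Product: 8 (4Z,6E)-5-hydroxy-1,7-bis(4-hydroxy-3-methoxyphenyl)hepta-4,6-dien-3-one (dihydrocurcumin, target)
Conditions: K2CO3 (3 equiv), degassed MeOH, 0 °C, Ar; then 1 M HCl to pH 4
Reagents that add atoms: none
Why: Base-mediated transesterification (Zemplén-type methanolysis) of an aryl acetate, the only ester present and a very reactive one. The β-keto-enol is deprotonated at once to its delocalised enolate, which methoxide does not attack, so that retro-Claisen cleavage is held back, and exclusion of oxygen suppresses autoxidation. Acidification returns the chelated 4Z enol, and the 6E alkene is not touched.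

## Compound list

1 | dehydrozingerone, (E)-4-(4-hydroxy-3-methoxyphenyl)but-3-en-2-one | CC(=O)/C=C/c1ccc(O)c(OC)c1 | starting material
2 | (E)-4-acetoxy-3-methoxycinnamaldehyde | CC(=O)Oc1ccc(/C=C/C=O)cc1OC | starting material
3 | dilithium phenoxide-enolate of 1 | C=C([O-])/C=C/c1ccc([O-])c(OC)c1.[Li+].[Li+] | intermediate
4 | dilithium aldolate (phenoxide and C3 alkoxide of 5, racemic) | COc1cc(/C=C/C(=O)CC([O-])/C=C/c2ccc(OC(C)=O)c(OC)c2)ccc1[O-].[Li+].[Li+] | intermediate
5 | (±)-(1E,6E)-1-(4-acetoxy-3-methoxyphenyl)-3-hydroxy-7-(4-hydroxy-3-methoxyphenyl)hepta-1,6-dien-5-one (racemic at C3) | COc1cc(/C=C/C(=O)CC(O)/C=C/c2ccc(OC(C)=O)c(OC)c2)ccc1O | intermediate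
6 | O-acetylcurcumin, (1E,6E)-1-(4-acetoxy-3-methoxyphenyl)-7-(4-hydroxy-3-methoxyphenyl)hepta-1,6-diene-3,5-dione, held on Cp*Ir–H (SMILES of the organic ligand) | COc1cc(/C=C/C(=O)CC(=O)/C=C/c2ccc(OC(C)=O)c(OC)c2)ccc1O | intermediate
7 | (4Z,6E)-1-(4-acetoxy-3-methoxyphenyl)-5-hydroxy-7-(4-hydroxy-3-methoxyphenyl)hepta-4,6-dien-3-one | COc1cc(/C=C/C(O)=C/C(=O)CCc2ccc(OC(C)=O)c(OC)c2)ccc1O | intermediate
8 | (4Z,6E)-5-hydroxy-1,7-bis(4-hydroxy-3-methoxyphenyl)hepta-4,6-dien-3-one (dihydrocurcumin) | COc1cc(/C=C/C(O)=C/C(=O)CCc2ccc(O)c(OC)c2)ccc1O | target

## Step count and risk

Total step count: 3. Longest linear sequence: 3 (1 or 2 → 5 → 7 → 8).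

**Step 2 (key step).** The most likely failure is slow or stalled turnover. Both the bound intermediate and the product are β-keto-enols, which can chelate iridium through both oxygens and displace the halide that the catalyst needs. Next in likelihood are loss of water across C3–C4 to a fully conjugated chain, and escape of the hydride from the metal–ligand pair. The latter would show up as hydrogen transfer between molecules and a disproportionation of oxidation levels.

The fallback gives up the internal redox and stores the saturated arm in the nucleophile. It sets out from 2. Zingerone F1 is doubly deprotonated with LDA at −78 °C (kinetic enolate at the methyl group) and added to 2 to give the saturated-arm ketol F2. Activated MnO2 in CH2Cl2 oxidises only the allylic carbinol and gives the styryl-ring acetate of the target F3. Methanolysis as in step 3 comes back to the route at 8.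

**Step 1.** The most likely failures are:
- incomplete second deprotonation or poor solubility of the aggregated dilithium species;
- transfer or loss of the acetyl group of 2 by attack or deprotonation through the enolate;
- retro-aldol cleavage or dehydration if the aldolate warms before the quench.

The fallback replaces the strongly basic dianion by a neutral silyl enol ether under Lewis acid activation. It sets out from 1. TMSOTf and Et3N in CH2Cl2 convert 1 into the bis-silylated 2-silyloxydiene F4. This adds to 2 under BF3·OEt2 at −78 °C (Mukaiyama aldol addition, 1,2 to the enal). A citric acid work-up strips both silyl groups and comes back to the route at 5.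

**Step 3.** The most likely failures are retro-Claisen cleavage of the β-diketone by methoxide and autoxidation of the phenoxide/enolate, if oxygen is not fully excluded or the exposure to base is long.

The fallback moves the deprotection in front of the diketone, so that the last step is the neutral isomerisation. It sets out from 2, which is methanolysed at the robust aldehyde stage to coniferaldehyde F5. This is silylated with TMSCl and Et3N to the trimethylsilyl ether F6. F6 is added to the dianion 3 at −78 °C, and a citric acid work-up cleaves the aryl silyl ether to give the fully unprotected ketol F7. The conditions of step 2 then take F7 directly to 8.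

## Further compounds

F1 | step 2 | zingerone, 4-(4-hydroxy-3-methoxyphenyl)butan-2-one | CC(=O)CCc1ccc(O)c(OC)c1
F2 | step 2 | (±)-(E)-7-(4-acetoxy-3-methoxyphenyl)-5-hydroxy-1-(4-hydroxy-3-methoxyphenyl)hept-6-en-3-one | COc1cc(CCC(=O)CC(O)/C=C/c2ccc(OC(C)=O)c(OC)c2)ccc1O
F3 | step 2 | (4Z,6E)-7-(4-acetoxy-3-methoxyphenyl)-5-hydroxy-1-(4-hydroxy-3-methoxyphenyl)hepta-4,6-dien-3-one | CC(=O)Oc1ccc(/C=C/C(O)=C/C(=O)CCc2ccc(O)c(OC)c2)cc1OC
F4 | step 1 | (E)-1-(3-methoxy-4-trimethylsilyloxyphenyl)-3-trimethylsilyloxybuta-1,3-diene | C=C(O[Si](C)(C)C)/C=C/c1ccc(O[Si](C)(C)C)c(OC)c1
F5 | step 3 | coniferaldehyde, (E)-4-hydroxy-3-methoxycinnamaldehyde | COc1cc(/C=C/C=O)ccc1O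
F6 | step 3 | (E)-3-methoxy-4-trimethylsilyloxycinnamaldehyde | COc1cc(/C=C/C=O)ccc1O[Si](C)(C)C
F7 | step 3 | (±)-(1E,6E)-5-hydroxy-1,7-bis(4-hydroxy-3-methoxyphenyl)hepta-1,6-dien-3-one | COc1cc(/C=C/C(=O)CC(O)/C=C/c2ccc(O)c(OC)c2)ccc1O
A1 | alternative 1 | vanillin | COc1cc(C=O)ccc1O
A2 | alternative 1 | acetylacetone | CC(=O)CC(C)=O
A3 | alternative 1 | (E)-6-(4-hydroxy-3-methoxyphenyl)hex-5-ene-2,4-dione | CC(=O)CC(=O)/C=C/c1ccc(O)c(OC)c1
A4 | alternative 1 | 6-(4-hydroxy-3-methoxyphenyl)hexane-2,4-dione | CC(=O)CC(=O)CCc1ccc(O)c(OC)c1
A5 | alternative 2 | curcumin | COc1cc(/C=C/C(O)=C/C(=O)/C=C/c2ccc(O)c(OC)c2)ccc1O
A6 | alternative 2 | tetrahydrocurcumin | COc1cc(CCC(=O)CC(=O)CCc2ccc(O)c(OC)c2)ccc1O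
A7 | alternative 3 | (E)-[4-(2-bromovinyl)-2-methoxyphenoxy](tert-butyl)dimethylsilane | COc1cc(/C=C/Br)ccc1O[Si](C)(C)C(C)(C)C
A8 | alternative 3 | carbon monoxide | [C-]#[O+]
A9 | alternative 3 | 4-[4-(tert-butyldimethylsilyloxy)-3-methoxyphenyl]butan-2-one | CC(=O)CCc1ccc(O[Si](C)(C)C(C)(C)C)c(OC)c1
A10 | alternative 3 | bis(tert-butyldimethylsilyl) ether of the target | COc1cc(/C=C/C(O)=C/C(=O)CCc2ccc(O[Si](C)(C)C(C)(C)C)c(OC)c2)ccc1O[Si](C)(C)C(C)(C)C
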